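**Plan**

- Retrosynthesis: the target is first given an extra tert-butoxycarbonyl group at C-2 of the propanoate (retro-decarboxylation). The C-2–C-3 bond between that malonate carbon and the benzylic carbon is cut next, then the hexacosyl ester C–O bond and the benzylic C–N bond of the electrophile.
- Forward: no ring is formed (the benzene ring is bought). Hexacosanol is esterified onto mono-tert-butyl malonate, 4-hydroxybenzaldehyde is turned into a benzyltrimethylammonium salt, the two halves are joined at C-2–C-3, and the surplus carboxyl is removed.
- Enabling feature: the free hydroxyl on the benzene ring sits para to the benzylic CH2 (C-3 of the propanoate). That carbon can therefore be unmasked as the exocyclic methylene of a para-quinone methide and attacked by a carbon nucleophile without phenol protection.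
- Stereochemistry: the target has no stereocentre. The malonate carbon is a stereocentre in two intermediates only, is formed racemic and is erased by the decarboxylation.

Key step: step 4

Remark on the chemistry: the C26 intermediates are waxy and poorly soluble when cold, so the chain-bearing steps are run in warm THF-containing mixtures.

**Route**

Step 1
Reactants: 1 4-hydroxybenzaldehyde; 2 dimethylamine
Product: 4 4-[(dimethylamino)methyl]phenol, via iminium acetate 3 (not isolated)
Conditions: Me2NH (2 M in THF, 2 equiv), NaBH(OAc)3 (1.5 equiv), AcOH (1 equiv), THF, 0 °C to rt; aq NaHCO3 work-up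
Reagents that add atoms: none
Why: Reductive amination: the aldehyde condenses with the secondary amine to an iminium ion, which NaBH(OAc)3 reduces faster than the electron-rich aldehyde, and the free phenol is inert to this mild hydride.

Step 2
Reactants: 4 4-[(dimethylamino)methyl]phenol
Product: 5 (4-hydroxybenzyl)trimethylammonium iodide
Conditions: MeI (1.2 equiv), acetone, 0 °C to rt, dark; filter the precipitated salt
Reagents that add atoms: iodomethane, CI
Why: Menshutkin quaternisation: the tertiary benzylic amine is far more nucleophilic than the un-ionised phenol, so with no added base only nitrogen should be methylated, and the salt should leave solution as it forms.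

Step 3
Reactants: 6 3-tert-butoxy-3-oxopropanoic acid (mono-tert-butyl malonate); 7 1-hexacosanol
Product: 8 tert-butyl hexacosyl malonate
Conditions: DCC (1.1 equiv), DMAP (0.1 equiv), CH2Cl2/THF, 0 °C to 35 °C; filter off the urea
Reagents that add atoms: none
Why: Steglich esterification: DCC activates the malonic half acid as its O-acylisourea, DMAP relays the acyl group to the primary alcohol, and the tert-butyl ester is untouched under these near-neutral conditions.

Step 4
Reactants: 5 (4-hydroxybenzyl)trimethylammonium iodide; 8 tert-butyl hexacosyl malonate
Product: 11 racemic tert-butyl hexacosyl 2-(4-hydroxybenzyl)malonate, via phenolate betaine 9 (not isolated), via para-quinone methide 10 (not isolated)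
Conditions: 8 (1.5 equiv), Cs2CO3 (2 equiv), dry THF/DMF (1:1), 60 °C, N2 sweep; 5 (1 equiv) in DMF added over 4–6 h by syringe pump; then aq NH4Cl
Reagents that add atoms: none
Why: Cs2CO3 deprotonates the phenol of 5, its most acidic site, and the phenolate betaine 9 expels trimethylamine by 1,6-elimination through the ring, giving para-quinone methide 10 at a low steady-state concentration. The caesium enolate of malonate 8 then adds through carbon to the exocyclic methylene (a 1,6-conjugate, vinylogous Michael addition), and rearomatisation to the phenolate makes the new C-2–C-3 bond irreversible. The closest known reaction type is the alkylation of active methylene compounds by quaternised phenolic Mannich bases, and by gramine methiodide, through elimination–addition. No ring is closed, and the malonate carbon becomes a stereocentre under no control, so 11 is racemic, which is immaterial because this centre is lost in step 6. The selectivity needed is mono-C-benzylation over bis-benzylation, O-attack and quinone methide oligomerisation; it is secured by adding 5 slowly to an excess of the enolate, by the softness of the malonate carbon, and by the lower acidity and greater hindrance of the monobenzylated malonate 11.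

Step 5
Reactants: 11 racemic tert-butyl hexacosyl 2-(4-hydroxybenzyl)malonate
Product: 12 racemic 3-(hexacosyloxy)-2-(4-hydroxybenzyl)-3-oxopropanoic acid
Conditions: CF3CO2H/CH2Cl2 (1:3), 0 °C to rt; co-evaporate with toluene
Reagents that add atoms: none
Why: Acidolysis of a tert-butyl ester by alkyl–oxygen cleavage: protonation releases the tert-butyl cation, which should leave as 2-methylpropene under dilute, cold conditions, while the primary hexacosyl ester and the phenol are stable to trifluoroacetic acid at room temperature.

Step 6
Reactants: 12 racemic 3-(hexacosyloxy)-2-(4-hydroxybenzyl)-3-oxopropanoic acid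
Product: 13 hexacosyl 3-(4-hydroxyphenyl)propanoate
Conditions: xylenes, 140 °C, N2; cool and crystallise, or silica gel chromatography
Reagents that add atoms: none
Why: Thermal decarboxylation of a malonic half acid through a cyclic six-centre transition state gives the ester enol, which tautomerises to the propanoate; the stereocentre disappears here and nothing else in the molecule is sensitive at this temperature.

**Compound list**

1 | 4-hydroxybenzaldehyde | O=Cc1ccc(O)cc1 | starting material
2 | dimethylamine | CNC | starting material
3 | N-(4-hydroxybenzylidene)-N-methylmethanaminium acetate (iminium acetate, not isolated) | C[N+](C)=Cc1ccc(O)cc1.CC(=O)[O-] | intermediate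
4 | 4-[(dimethylamino)methyl]phenol | CN(C)Cc1ccc(O)cc1 | intermediate
5 | (4-hydroxybenzyl)trimethylammonium iodide | C[N+](C)(C)Cc1ccc(O)cc1.[I-] | intermediate
6 | 3-tert-butoxy-3-oxopropanoic acid (mono-tert-butyl malonate) | OC(=O)CC(=O)OC(C)(C)C | starting material
7 | 1-hexacosanol | CCCCCCCCCCCCCCCCCCCCCCCCCCO | starting material
8 | tert-butyl hexacosyl malonate | CCCCCCCCCCCCCCCCCCCCCCCCCCOC(=O)CC(=O)OC(C)(C)C | intermediate
9 | 4-[(trimethylammonio)methyl]phenolate (phenolate betaine, not isolated) | C[N+](C)(C)Cc1ccc([O-])cc1 | intermediate
10 | 4-methylidenecyclohexa-2,5-dien-1-one (para-quinone methide, not isolated) | C=C1C=CC(=O)C=C1 | intermediate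
11 | racemic tert-butyl hexacosyl 2-(4-hydroxybenzyl)malonate | CCCCCCCCCCCCCCCCCCCCCCCCCCOC(=O)C(Cc1ccc(O)cc1)C(=O)OC(C)(C)C | intermediate
12 | racemic 3-(hexacosyloxy)-2-(4-hydroxybenzyl)-3-oxopropanoic acid | CCCCCCCCCCCCCCCCCCCCCCCCCCOC(=O)C(Cc1ccc(O)cc1)C(O)=O | intermediate
13 | hexacosyl 3-(4-hydroxyphenyl)propanoate | CCCCCCCCCCCCCCCCCCCCCCCCCCOC(=O)CCc1ccc(O)cc1 | target

**Step count**

Total steps: 6. Longest linear sequence: 5 steps (steps 1, 2, 4, 5, 6); the malonate arm (step 3) joins at step 4.

**Steps most likely to fail**

1. Step 4. The quinone methide may oligomerise, or the malonate may be benzylated twice, faster than mono-addition occurs; the elimination may also be sluggish at a temperature the waxy malonate tolerates. Fallback: the same C-2–C-3 bond is made at the aldehyde oxidation level. Setting out from 1 and 8, a Knoevenagel condensation (piperidine, AcOH, toluene, Dean–Stark reflux) should give tert-butyl hexacosyl 2-(4-hydroxybenzylidene)malonate F1 as an E/Z mixture. Hydrogenation of its electron-poor alkene (H2, Pd/C, THF/EtOAc, rt) then comes back to the route at 11.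

2. Step 5. The liberated tert-butyl cation may alkylate the phenol ring ortho to the hydroxyl, or cleavage may stall in the poorly solvated waxy substrate. Fallback: the acid-labile ester is replaced by one removed under neutral conditions. Setting out from 7, DCC/DMAP esterification with commercial 3-(benzyloxy)-3-oxopropanoic acid should give benzyl hexacosyl malonate F2. Benzylation of F2 with 5 under the conditions of step 4 should give racemic benzyl hexacosyl 2-(4-hydroxybenzyl)malonate F3. Hydrogenolysis of the benzyl ester (H2, Pd/C, THF/EtOAc, rt) then comes back to the route at 12.

3. Step 3. The O-acylisourea may rearrange to an unreactive N-acylurea, or the activated malonic half ester may self-condense through its ketene, while the sparingly soluble alcohol reacts slowly. Fallback: the order of ester formation is reversed. Setting out from 7, heating with Meldrum's acid (2,2-dimethyl-1,3-dioxane-4,6-dione) in toluene at reflux should open the dioxanedione and give hexacosyl hydrogen malonate F4. tert-Butylation of its free acid with tert-butyl 2,2,2-trichloroacetimidate (cat. BF3·OEt2, CH2Cl2/cyclohexane, rt) then comes back to the route at 8.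

**Further compounds**

F1 | step 4 | tert-butyl hexacosyl 2-(4-hydroxybenzylidene)malonate (E/Z mixture) | CCCCCCCCCCCCCCCCCCCCCCCCCCOC(=O)C(=Cc1ccc(O)cc1)C(=O)OC(C)(C)C
F2 | step 5 | benzyl hexacosyl malonate | CCCCCCCCCCCCCCCCCCCCCCCCCCOC(=O)CC(=O)OCc1ccccc1
F3 | step 5 | racemic benzyl hexacosyl 2-(4-hydroxybenzyl)malonate | CCCCCCCCCCCCCCCCCCCCCCCCCCOC(=O)C(Cc1ccc(O)cc1)C(=O)OCc1ccccc1
F4 | step 3 | hexacosyl hydrogen malonate | CCCCCCCCCCCCCCCCCCCCCCCCCCOC(=O)CC(O)=O
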